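- The easy step first: zeta reads 3% of its substrate at 4.00 h, so I expect little substrate in oak when you come.

the same everywhere: substrate 0.050 M

| flask | reagent | remark | time |
|---|---|---|---|
| zeta | 0.055 M | run made earlier |  |
| gamma | 0.16 M | run made earlier |  |
| oak | 0.0750 M |  | 40 h |
| alder | 0.0400 M |  | 40 h |
| ash | 0.125 M |  | 40 h |

- zeta (time / h: first product / %, substrate / %): 2.50: 27, 12; 4.00: 31, 3; 8.00: 34, 2; 15.0: 34, 2; 30.0: 32, 0
- gamma (time / h: first product / %, substrate / %): 6.00: 47, 0; 12.0: 41, 0; 15.0: 43, 0; 25.0: 38, 1; 30.0: 35, 1

(scatter of a reading: 2 percentage points)

- which of these holds the largest part of the substrate at the end of oak (other mono adduct / bis adduct / first product / substrate)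
- which of these holds the largest part of the substrate at the end of alder (other mono adduct / bis adduct / first product / substrate)
- which of these holds the largest part of the substrate at the end of ash (other mono adduct / bis adduct / first product / substrate)
- first product at the end of oak, in percent of the substrate charged

- the earlier runs were read with a standard deviation of 2 percentage points

- I start at the early end: first product reads 34% at 8.00 h in zeta and 47% at 6.00 h in gamma, and a straight line in reagent charge puts oak near 36.5%.
- At the late end, gamma's first product reads 35% at 30.0 h. I take free reagent as charge less substrate charged, 0.110 M, and treat the fall as pseudo-first-order. This gives a reading, with its scatter, of 0.112 /M/h: the fading constant, the fraction of first product lost per hour per molar of free reagent.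
- In oak the same subtraction leaves 0.0250 M, so I reckon first product's half-life at 248 h, longer than the 40 h run. Joining both ends, I expect 32.6% first product at the end of oak.
- Please add no reagent to oak: in this reckoning, fading goes with free reagent.
- The forecast says 36%, and names other mono adduct as largest in oak, other mono adduct in alder and other mono adduct in ash, holding that “it is the main mono product at low reagent”.

    substrate + reagent → first product + released group (k = 0.130 /M/min)
    substrate + reagent → other mono adduct + released group (k = 0.0800 /M/min)
    reagent + first product → bis adduct + released group (k = 0.00160 /M/min)
    reagent + other mono adduct → bis adduct + released group (k = 0.610 /M/min)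
    2 substrate → homo dimer (k = 0.190 /M/min)

Oak ends with 33.4% first product, 27.5% bis adduct and 0% other mono adduct; first product leads alder and bis adduct leads ash. In oak, substrate and reagent first made first product and other mono adduct, while substrate also paired to homo dimer, which stands at 39.0%, and other mono adduct passed on to bis adduct, that turnover being mid-way by 1.16 h; afterwards reagent slowly turned first product into bis adduct. With each flask's mean reagent between 40.0 h and 400 h, the fading constant of 0.112 /M/h takes oak's 33.4% first product to 11.8% against oak's 14.1%, and ash's 34.2% to 2.83% against ash's 4.40%.

The readings stem from a simulated flask for an exercise, noise included.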